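**Plan**
- Target 12 is (2R)-7-bromo-6-hydroxy-2-(4-hydroxy-4-methylpentyl)-2-methylchroman-4-one (ring A = benzene ring, ring B = pyranone; atoms O1, C2, C3, C4, C4a–C8a).
- Enabling feature: C2 with its methyl, C3 and the three-CH2 chain ending in the gem-dimethyl carbinol is a linalyl unit bound through O1 to ring A, and C4 is an acyl carbon on C4a ortho to O1. C3 can therefore come as the vinyl CH of a linalyl aryl ether and C4 as a salicylate ester carbon.
- Retrosynthesis: (a) C4 ketone and C6 phenol from a 4-methoxy-2H-chromene MOM ether; (b) C3=C4 cut by ring-closing metathesis; (c) 1-methoxyvinyl group from the methyl ester, chain alcohol from the trisubstituted alkene; (d) O1–C2 cut to a salicylate phenol and geranyl methyl carbonate.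
- Forward: ring A building block 4 (three steps from 4-bromo-2,5-dimethoxybenzaldehyde), then O1–C2 by palladium allylic etherification, chain hydration, ester methylenation, ring B by C3=C4 metathesis, and acid to unmask ketone and phenol.
- Stereochemistry: the only stereocenter, C2, is set in step 5 by the chiral palladium catalyst. No later step breaks a bond at C2 and no base is used after ring closure, so retro-oxa-Michael scrambling is avoided.

Key step: step 8

Assumption: for the E carbonate 6 the (R,R)-ligand is taken to deliver the R ether 7; should the sense of induction prove opposite, the (S,S)-ligand is used and nothing else changes.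

Step 1
Reactants: 1 4-bromo-2,5-dimethoxybenzaldehyde
Product: 2 methyl 4-bromo-2,5-dimethoxybenzoate
Conditions: I2, KOH, MeOH, 0 °C
Reagents that add atoms: methanol, CO
Why: Oxidative esterification of an aromatic aldehyde (hemiacetal oxidized by hypoiodite) should give the methyl ester directly, the aryl bromide and methyl ethers being inert.

Step 2
Reactants: 2 methyl 4-bromo-2,5-dimethoxybenzoate
Product: 3 methyl 4-bromo-2,5-dihydroxybenzoate
Conditions: BBr3, CH2Cl2, −78 → 0 °C; MeOH then H2O quench
Reagents that add atoms: none
Why: Lewis-acid cleavage of aryl methyl ethers (bromide attack on the O-complexed methyl) should free both phenols, the methyl ester being much slower to cleave at or below 0 °C.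

Step 3
Reactants: 3 methyl 4-bromo-2,5-dihydroxybenzoate
Product: 4 methyl 4-bromo-2-hydroxy-5-(methoxymethoxy)benzoate
Conditions: MOMCl (1.05 equiv), iPr2NEt, CH2Cl2, 0 °C
Reagents that add atoms: chloromethyl methyl ether, COCCl
Why: Chemoselective O-alkylation should occur at the free C5 hydroxyl, because the C2 hydroxyl is held in a hydrogen bond to the ester carbonyl and is far less nucleophilic.

Step 4
Reactants: 5 geraniol
Product: 6 geranyl methyl carbonate, (2E)-3,7-dimethylocta-2,6-dien-1-yl methyl carbonate
Conditions: ClCO2Me, pyridine, CH2Cl2, 0 °C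
Reagents that add atoms: methyl chloroformate, COC(=O)Cl
Why: Acylation of the primary allylic alcohol with a chloroformate should give the carbonate with the E alkene unchanged.

Step 5
Reactants: 4 methyl 4-bromo-2-hydroxy-5-(methoxymethoxy)benzoate; 6 geranyl methyl carbonate
Product: 7 methyl 4-bromo-2-{[(3R)-3,7-dimethylocta-1,6-dien-3-yl]oxy}-5-(methoxymethoxy)benzoate
Conditions: Pd2(dba)3·CHCl3 (2 mol %), (R,R)-DACH-phenyl Trost ligand (6 mol %), CH2Cl2, rt
Reagents that add atoms: none
Why: Tsuji–Trost asymmetric allylic alkylation: zerovalent palladium ionizes the carbonate to a π-geranyl complex, and the phenoxide released on decarboxylation attacks the more substituted allyl terminus inside the chiral ligand pocket, which selects one enantioface and sets the fully substituted C–O stereocenter (future C2) as R.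

Step 6
Reactants: 7 methyl 4-bromo-2-{[(3R)-3,7-dimethylocta-1,6-dien-3-yl]oxy}-5-(methoxymethoxy)benzoate
Product: 8 methyl 4-bromo-2-{[(3R)-7-hydroxy-3,7-dimethyloct-1-en-3-yl]oxy}-5-(methoxymethoxy)benzoate
Conditions: Co(acac)2 (20 mol %), PhSiH3, O2 (1 atm), THF, rt
Reagents that add atoms: dioxygen, O=O
Why: Mukaiyama hydration should be selective because hydrogen-atom transfer from the cobalt hydride goes to the trisubstituted alkene (tertiary radical, trapped by O2 and reduced to the Markovnikov alcohol) faster than to the vinyl group on the fully substituted carbon; the stereocenter is not involved.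

Step 7
Reactants: 8 methyl 4-bromo-2-{[(3R)-7-hydroxy-3,7-dimethyloct-1-en-3-yl]oxy}-5-(methoxymethoxy)benzoate
Product: 9 (6R)-6-[5-bromo-4-(methoxymethoxy)-2-(1-methoxyethenyl)phenoxy]-2,6-dimethyloct-7-en-2-ol
Conditions: Cp2Ti(μ-CH2)(μ-Cl)AlMe2 (Tebbe reagent, 3 equiv), pyridine, THF–toluene, −40 °C → rt; aq. NaOH quench; Et3N-deactivated silica
Reagents that add atoms: Tebbe reagent, C[Al](C)C[Ti](Cl)(C1C=CC=C1)C1C=CC=C1
Why: Tebbe methylenation (titanium methylidene, oxatitanacyclobutane, loss of the titanium oxo unit) should turn the aryl ester into the 1-methoxyvinyl group, pyridine masking the aluminium Lewis acid and the tertiary alcohol merely consuming one equivalent as a titanium alkoxide that returns on work-up.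

Step 8
Reactants: 9 (6R)-6-[5-bromo-4-(methoxymethoxy)-2-(1-methoxyethenyl)phenoxy]-2,6-dimethyloct-7-en-2-ol
Product: 10 5-[(2R)-7-bromo-4-methoxy-6-(methoxymethoxy)-2-methyl-2H-chromen-2-yl]-2-methylpentan-2-ol
Conditions: second-generation Grubbs catalyst (H2IMes)(PCy3)Cl2Ru=CHPh (5–10 mol %), toluene (0.005 M), 70 °C, argon sparge
Reagents that add atoms: none
Why: Ring-closing olefin metathesis: the ruthenium alkylidene exchanges onto the linalyl vinyl group, adds across the 1-methoxyvinyl group through a ruthenacyclobutane and cycloreverts with loss of ethene, so the vinyl CH becomes C3 and the former ester carbon becomes C4 with its oxygen still attached. The closest known reaction types are the metathesis of styrenyl allyl ethers to 2H-chromenes and of acyclic enol ethers to cyclic enol ethers. Ring B closes as a six-membered ring by intramolecular metathesis of two terminal alkenes held ortho on ring A, helped by the gem-dialkyl effect of the fully substituted C2. No stereocenter is formed, and C2 keeps its configuration because none of its bonds takes part. The step needs the catalyst to pair the vinyl group only with the enol ether: the trisubstituted chain alkene, which would close a cyclopentene with the vinyl group as linalool-type dienes do, was removed in step 6, and the free alcohol, aryl bromide and MOM acetal are tolerated by ruthenium.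

Step 9
Reactants: 10 5-[(2R)-7-bromo-4-methoxy-6-(methoxymethoxy)-2-methyl-2H-chromen-2-yl]-2-methylpentan-2-ol
Product: 12 (2R)-7-bromo-6-hydroxy-2-(4-hydroxy-4-methylpentyl)-2-methylchroman-4-one, via MOM-protected chromanone 11 (not isolated)
Conditions: 2 M aq. HCl, THF–MeOH, rt → 40 °C
Reagents that add atoms: water, O
Why: Acid hydrolysis of the enol ether (C3 protonation, water addition to the C4 oxocarbenium, loss of methanol) followed by MOM acetal hydrolysis should give the ketone and the phenol, and under acid the C2 ether does not undergo the base-induced retro-oxa-Michael opening that would scramble the stereocenter.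

**Compound list**
1 | 4-bromo-2,5-dimethoxybenzaldehyde | O=Cc1cc(OC)c(Br)cc1OC | starting material
2 | methyl 4-bromo-2,5-dimethoxybenzoate | COC(=O)c1cc(OC)c(Br)cc1OC | intermediate
3 | methyl 4-bromo-2,5-dihydroxybenzoate | COC(=O)c1cc(O)c(Br)cc1O | intermediate
4 | methyl 4-bromo-2-hydroxy-5-(methoxymethoxy)benzoate | COC(=O)c1cc(OCOC)c(Br)cc1O | intermediate
5 | geraniol, (2E)-3,7-dimethylocta-2,6-dien-1-ol | CC(C)=CCC/C(C)=C/CO | starting material
6 | geranyl methyl carbonate, (2E)-3,7-dimethylocta-2,6-dien-1-yl methyl carbonate | CC(C)=CCC/C(C)=C/COC(=O)OC | intermediate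
7 | methyl 4-bromo-2-{[(3R)-3,7-dimethylocta-1,6-dien-3-yl]oxy}-5-(methoxymethoxy)benzoate | CC(C)=CCC[C@](Oc1cc(Br)c(OCOC)cc1C(=O)OC)(C)C=C | intermediate
8 | methyl 4-bromo-2-{[(3R)-7-hydroxy-3,7-dimethyloct-1-en-3-yl]oxy}-5-(methoxymethoxy)benzoate | CC(C)(O)CCC[C@](Oc1cc(Br)c(OCOC)cc1C(=O)OC)(C)C=C | intermediate
9 | (6R)-6-[5-bromo-4-(methoxymethoxy)-2-(1-methoxyethenyl)phenoxy]-2,6-dimethyloct-7-en-2-ol | CC(C)(O)CCC[C@](Oc1cc(Br)c(OCOC)cc1C(=C)OC)(C)C=C | intermediate
10 | 5-[(2R)-7-bromo-4-methoxy-6-(methoxymethoxy)-2-methyl-2H-chromen-2-yl]-2-methylpentan-2-ol | CC(C)(O)CCC[C@]1(C)C=C(OC)c2cc(OCOC)c(Br)cc2O1 | intermediate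
11 | (2R)-7-bromo-2-(4-hydroxy-4-methylpentyl)-6-(methoxymethoxy)-2-methylchroman-4-one | CC(C)(O)CCC[C@]1(C)CC(=O)c2cc(OCOC)c(Br)cc2O1 | intermediate
12 | (2R)-7-bromo-6-hydroxy-2-(4-hydroxy-4-methylpentyl)-2-methylchroman-4-one | CC(C)(O)CCC[C@]1(C)CC(=O)c2cc(O)c(Br)cc2O1 | target

**Step count**
Total steps: 9. Longest linear sequence: 8 (steps 1, 2, 3, 5, 6, 7, 8, 9); step 4 is a one-step side branch.

**Steps most likely to fail**

1. Step 5. What may go wrong: phenoxide attack at the unsubstituted allyl terminus (linear geranyl ether), re-ionization of the product ether by zerovalent palladium with erosion of enantiopurity, or an induction sense other than the assumed one. The fallback sets out from phenol 4 and replaces asymmetric catalysis by propargylation and resolution.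
   - Racemic 3,7-dimethyloct-6-en-1-yn-3-ol (commercial) is converted with n-BuLi and ClCO2Me into 3,7-dimethyloct-6-en-1-yn-3-yl methyl carbonate F1.
   - Copper-catalysed propargylic etherification of 4 with it (CuCl2·2H2O, DBU, MeCN, 0 °C, copper allenylidene) should give only the tertiary ether, the racemic aryl propargyl ether F2.
   - Semi-hydrogenation of the alkyne (H2, Pd/CaCO3 poisoned with Pb(OAc)2, quinoline) should give the racemic linalyl aryl ether F3.
   - The enantiomers are separated by preparative chromatography on a chiral stationary phase; the R enantiomer is 7, where the route is rejoined.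

2. Step 8. What may go wrong: slow initiation at the hindered vinyl group and at the 1,1-disubstituted enol ether, so that the catalyst decomposes before ring closure; thermal aryl Claisen shift or adventitious enol ether hydrolysis at 70 °C. The fallback sets out from ester 8, closes ring B at the alkene oxidation level and oxygenates C4 afterwards.
   - DIBAL-H reduction should give the benzylic alcohol F4, and MnO2 the aldehyde F5.
   - Wittig methylenation (Ph3P=CH2) should give the styrene F6.
   - Metathesis with the second-generation Grubbs catalyst (CH2Cl2, 40 °C), which can initiate at the unhindered styrene, should give the 2H-chromene F7.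
   - Markovnikov hydration by hydrogen-atom transfer (Co(acac)2, PhSiH3, O2; benzylic C4 radical) should give the chroman-4-ol F8.
   - Dess–Martin oxidation should give 11, where the route is rejoined; the acid of step 9 then gives 12.

3. Step 6. What may go wrong: hydrogen-atom transfer to the vinyl group as well, or cyclization of the tertiary radical onto the vinyl group before oxygen trapping. The fallback sets out from geraniol 5 and installs the chain alcohol before the ether is made.
   - Oxymercuration–demercuration (Hg(OAc)2, THF–H2O; NaBH4, NaOH), selective for the distal alkene because the 2,3-alkene is deactivated by the allylic oxygen, should give the diol F9.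
   - Acylation of the primary hydroxyl only (ClCO2Me, pyridine) should give the hydroxy carbonate F10.
   - Allylic etherification of phenol 4 with F10 under the conditions of step 5 should give 8 directly, where the route is rejoined.

Further compounds
F1 | step 5 | 3,7-dimethyloct-6-en-1-yn-3-yl methyl carbonate (racemic) | C#CC(C)(OC(=O)OC)CCC=C(C)C
F2 | step 5 | methyl 4-bromo-2-[(3,7-dimethyloct-6-en-1-yn-3-yl)oxy]-5-(methoxymethoxy)benzoate (racemic) | C#CC(C)(Oc1cc(Br)c(OCOC)cc1C(=O)OC)CCC=C(C)C
F3 | step 5 | methyl 4-bromo-2-[(3,7-dimethylocta-1,6-dien-3-yl)oxy]-5-(methoxymethoxy)benzoate (racemic) | C=CC(C)(Oc1cc(Br)c(OCOC)cc1C(=O)OC)CCC=C(C)C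
F4 | step 8 | (6R)-6-[5-bromo-2-(hydroxymethyl)-4-(methoxymethoxy)phenoxy]-2,6-dimethyloct-7-en-2-ol | CC(C)(O)CCC[C@](Oc1cc(Br)c(OCOC)cc1CO)(C)C=C
F5 | step 8 | 4-bromo-2-{[(3R)-7-hydroxy-3,7-dimethyloct-1-en-3-yl]oxy}-5-(methoxymethoxy)benzaldehyde | CC(C)(O)CCC[C@](Oc1cc(Br)c(OCOC)cc1C=O)(C)C=C
F6 | step 8 | (6R)-6-[5-bromo-2-ethenyl-4-(methoxymethoxy)phenoxy]-2,6-dimethyloct-7-en-2-ol | CC(C)(O)CCC[C@](Oc1cc(Br)c(OCOC)cc1C=C)(C)C=C
F7 | step 8 | 5-[(2R)-7-bromo-6-(methoxymethoxy)-2-methyl-2H-chromen-2-yl]-2-methylpentan-2-ol | CC(C)(O)CCC[C@]1(C)C=Cc2cc(OCOC)c(Br)cc2O1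
F8 | step 8 | (2R)-7-bromo-2-(4-hydroxy-4-methylpentyl)-6-(methoxymethoxy)-2-methylchroman-4-ol (C4 epimers) | CC(C)(O)CCC[C@]1(C)CC(O)c2cc(OCOC)c(Br)cc2O1
F9 | step 6 | (2E)-3,7-dimethyloct-2-ene-1,7-diol | CC(C)(O)CCC/C(C)=C/CO
F10 | step 6 | (2E)-7-hydroxy-3,7-dimethyloct-2-en-1-yl methyl carbonate | CC(C)(O)CCC/C(C)=C/COC(=O)OC
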